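The dihydropyran ring of the chroman (O1–C2–C3–C4–C4a–C8a) is opened by a retro-oxa-[4+2] that copies the presumed biosynthesis. Ring A with C4 becomes an ortho-quinone methide, and C2=C3 becomes an (E)-hydroxystyrene carrying the diformylphloroglucinol ring B. In one operation a chiral phosphoric acid ionises a racemic benzylic alcohol to the planar methide (enantioconvergent) and forges O1–C2 and C3–C4 with all three stereocentres. The step exploits three features: the phenolic O1 ortho to C4, the C5 oxygen peri to C4 (kept as OMe, it fixes which oxygen closes and the methide geometry), and the ortho-hydroxyls of ring B. Precursors: alcohol 9 and styrene 5.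

Key step: step 5

Numbering: chroman numbering of the target is used throughout (O1, aryl-bearing C2, isopropyl-bearing C3, isobutyl-bearing C4, C4a, C5–C8, C8a). Ring A is the benzo ring and ring B is the aryl group on C2. The target is (2R,3R,4S), that is 2,3-trans and 3,4-cis.

Assumption: the (R)-configured acid is taken to leave open the face of the methide that leads to the (2R,3R,4S) series; if the sense of induction proves opposite, its (S)-enantiomer is used without other change.

Step 1
Reactants: 1 2,4,6-trimethoxybenzene-1,3,5-tricarbaldehyde; 2 isobutylmagnesium bromide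
Product: 3 rac-5-(1-hydroxy-3-methylbutyl)-2,4,6-trimethoxybenzene-1,3-dicarbaldehyde
Conditions: 2 (1.0 equiv, slow addition), THF, −78 °C; then H2O/aq NH4Cl
Reagents that add atoms: none
Why: Grignard 1,2-addition to one of the three equivalent formyl groups of the C3-symmetric trialdehyde, held at mono-addition by stoichiometry and by the deactivating magnesium alkoxide that forms; the new carbinol centre is racemic and is erased in step 2.

Step 2
Reactants: 3 rac-5-(1-hydroxy-3-methylbutyl)-2,4,6-trimethoxybenzene-1,3-dicarbaldehyde
Product: 4 2,4,6-trimethoxy-5-[(E)-3-methylbut-1-enyl]benzene-1,3-dicarbaldehyde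
Conditions: p-toluenesulfonic acid monohydrate (5 mol %), toluene, 90 °C, Dean–Stark trap
Reagents that add atoms: none
Why: Acid-catalysed E1 dehydration through the 2,4,6-trimethoxybenzyl cation should give the conjugated alkene as the thermodynamically favoured (E)-isomer, because the (Z)-isomer would press the isopropyl group against an ortho-methoxy group, and with no free phenol present no quinone methide and hence no dimer can form.

Step 3
Reactants: 4 2,4,6-trimethoxy-5-[(E)-3-methylbut-1-enyl]benzene-1,3-dicarbaldehyde
Product: 5 2,4,6-trihydroxy-5-[(E)-3-methylbut-1-enyl]benzene-1,3-dicarbaldehyde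
Conditions: BBr3 (5 equiv), CH2Cl2, −78 to 0 °C; cold aq NaH2PO4 quench; used promptly
Reagents that add atoms: none
Why: Lewis-acid aryl methyl ether cleavage, eased because every methoxy group is ortho to a formyl group (chelation) and twisted out of the ring plane, with the disubstituted alkene tolerated as in stilbenoid demethylations, so that the (E)-geometry is kept.

Step 4
Reactants: 6 4-hydroxy-2,6-dimethoxybenzaldehyde; 7 3-methylbutanal (isovaleraldehyde)
Product: 9 rac-4-hydroxy-3-(1-hydroxy-3-methylbutyl)-2,6-dimethoxybenzaldehyde, via bromomagnesium phenoxide 8 (not isolated)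
Conditions: EtMgBr (1.0 equiv), Et2O, 0 °C; solvent exchange to CH2Cl2; 7 (1.2 equiv), 0 °C to rt; pH 7 buffer; Et3N-deactivated silica
Reagents that add atoms: ethylmagnesium bromide, CC[Mg]Br (supplies Mg and Br of intermediate 8 only; nothing of it remains in 9)
Why: Magnesium-phenoxide-mediated ortho-specific hydroxyalkylation (the higher-aldehyde counterpart of the Casnati–Skattebøl formylation): the phenoxide binds 7 and delivers it through a six-membered chelate to one of the two equivalent ortho carbons, which are further activated by an ortho and a para methoxy group, while the ring's own formyl group is a hindered vinylogous carboxylate that does not compete; the carbinol centre is racemic and is erased in step 5.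

Step 5
Reactants: 9 rac-4-hydroxy-3-(1-hydroxy-3-methylbutyl)-2,6-dimethoxybenzaldehyde; 5 2,4,6-trihydroxy-5-[(E)-3-methylbut-1-enyl]benzene-1,3-dicarbaldehyde
Product: 11 (2R,3R,4S)-2-(3,5-diformyl-2,4,6-trihydroxyphenyl)-4-isobutyl-3-isopropyl-5,7-dimethoxychroman-6-carbaldehyde, via ortho-quinone methide 10 (not isolated)
Conditions: (R)-3,3'-bis(2,4,6-triisopropylphenyl)-1,1'-binaphthyl-2,2'-diyl hydrogen phosphate (10 mol %), 5 (2.5 equiv, excess recovered), 9 added by syringe pump, CH2Cl2, 4 Å molecular sieves, 0 °C
Reagents that add atoms: none
Why: The acid dehydrates racemic 9, so that both enantiomers converge on the planar methide 10 held by a hydrogen bond to the catalyst, whose phosphoryl oxygen at the same time binds a free ortho-hydroxyl of 5, and an asynchronous inverse-electron-demand oxa-[4+2] cycloaddition follows in which C3–C4 bonding runs ahead of O1–C2 bonding. The closest known reaction type is the chiral-phosphoric-acid-catalysed cycloaddition of ortho-hydroxybenzyl alcohols with ortho-hydroxystyrenes to 2,3,4-trisubstituted chromans, and in achiral form it is the presumed biosynthetic dimerisation of formylated phloroglucinols. The one ring that closes, the dihydropyran, closes in the [4+2] cycloaddition mode (counted stepwise it would be a 6-exo-trig oxa-Michael closure of O1 onto C2). C2 and C3 should become trans because the (E)-geometry of 5 is transferred (and because O1–C2 closure is reversible, so that the diequatorial arrangement is also the thermodynamic one), while C3 and C4 should become cis because allylic strain with the C5 methoxy group turns the isobutyl group of 10 toward the carbonyl oxygen (Z-methide) and ring B stacks endo under ring A, which leaves isobutyl pseudo-axial and isopropyl and aryl pseudo-equatorial. The absolute configuration at C4, and through these relations at C3 and C2, is set by the catalyst pocket, which leaves one face of bound 10 open. The step needs site, orientation and cross selectivity: only O1 is free on ring A, 5 has no aromatic C–H so only its alkene carbon can attack, the polarity of methide and styrene pairs C3 with C4, and self-coupling of 10 through its styrene tautomer is held down by excess 5 and slow addition of 9.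

Step 6
Reactants: 11 (2R,3R,4S)-2-(3,5-diformyl-2,4,6-trihydroxyphenyl)-4-isobutyl-3-isopropyl-5,7-dimethoxychroman-6-carbaldehyde
Product: 12 (2R,3R,4S)-2-(3,5-diformyl-2,4,6-trihydroxyphenyl)-5,7-dihydroxy-4-isobutyl-3-isopropylchroman-6-carbaldehyde (target)
Conditions: BBr3 (8 equiv), CH2Cl2, −78 to −10 °C; cold aq NaH2PO4 quench
Reagents that add atoms: none
Why: Chelation-assisted Lewis-acid cleavage of the two methoxy groups that flank the C6 formyl group (the 2,6-dimethoxybenzaldehyde to 2,6-dihydroxybenzaldehyde reaction type); immediate borylation of the ring B phenols and complexation of all formyl groups make both rings electron-poor and should keep the O1–C2 bond closed, the freed C5 oxygen stays in a boron chelate until the quench, and no stereocentre is touched.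

Compound list
1 | 2,4,6-trimethoxybenzene-1,3,5-tricarbaldehyde | COc1c(C=O)c(OC)c(C=O)c(OC)c1C=O | starting material
2 | isobutylmagnesium bromide | CC(C)C[Mg]Br | starting material
3 | rac-5-(1-hydroxy-3-methylbutyl)-2,4,6-trimethoxybenzene-1,3-dicarbaldehyde | CC(C)CC(O)c1c(OC)c(C=O)c(OC)c(C=O)c1OC | intermediate
4 | 2,4,6-trimethoxy-5-[(E)-3-methylbut-1-enyl]benzene-1,3-dicarbaldehyde | CC(C)/C=C/c1c(OC)c(C=O)c(OC)c(C=O)c1OC | intermediate
5 | 2,4,6-trihydroxy-5-[(E)-3-methylbut-1-enyl]benzene-1,3-dicarbaldehyde | CC(C)/C=C/c1c(O)c(C=O)c(O)c(C=O)c1O | intermediate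
6 | 4-hydroxy-2,6-dimethoxybenzaldehyde | COc1cc(O)cc(OC)c1C=O | starting material
7 | 3-methylbutanal | CC(C)CC=O | starting material
8 | bromomagnesium 4-formyl-3,5-dimethoxyphenoxide | COc1cc(O[Mg]Br)cc(OC)c1C=O | intermediate
9 | rac-4-hydroxy-3-(1-hydroxy-3-methylbutyl)-2,6-dimethoxybenzaldehyde | CC(C)CC(O)c1c(O)cc(OC)c(C=O)c1OC | intermediate
10 | (3Z)-2,6-dimethoxy-3-(3-methylbutylidene)-4-oxocyclohexa-1,5-diene-1-carbaldehyde (ortho-quinone methide, isobutyl cis to the ring carbonyl) | O=C1C=C(OC)C(C=O)=C(OC)/C1=C/CC(C)C | intermediate
11 | (2R,3R,4S)-2-(3,5-diformyl-2,4,6-trihydroxyphenyl)-4-isobutyl-3-isopropyl-5,7-dimethoxychroman-6-carbaldehyde | CC(C)C[C@@H]1c2c(cc(OC)c(C=O)c2OC)O[C@@H](c2c(O)c(C=O)c(O)c(C=O)c2O)[C@@H]1C(C)C | intermediate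
12 | (2R,3R,4S)-2-(3,5-diformyl-2,4,6-trihydroxyphenyl)-5,7-dihydroxy-4-isobutyl-3-isopropylchroman-6-carbaldehyde | CC(C)C[C@@H]1c2c(cc(O)c(C=O)c2O)O[C@@H](c2c(O)c(C=O)c(O)c(C=O)c2O)[C@@H]1C(C)C | target

Total step count: 6. Longest linear sequence: 5 (steps 1, 2, 3, 5, 6).

Steps most likely to fail

Step 5. Several things may go wrong:
- The methide may tautomerise to its own, more nucleophilic styrene and couple with itself.
- The roles of the partners may reverse if 5 is protonated.
- The acidic phenols of 5 may ionise 9 outside the catalyst pocket, giving a racemic background reaction.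
- Facial or endo/exo discrimination may be weak.

The fallback sets out from 9 and returns at 11. It replaces acid activation by base activation. Alcohol 9 is treated with p-toluenesulfinic acid in CH2Cl2 (SN1 substitution through the methide) to give the storable sulfone 4-hydroxy-2,6-dimethoxy-3-[3-methyl-1-(4-methylphenyl)sulfonylbutyl]benzaldehyde F1. F1 and 5 are then combined under liquid–liquid phase-transfer conditions (toluene/aq K2CO3, N-(9-anthracenylmethyl)cinchonidinium or -cinchoninium chloride, the pseudoenantiomer required for (2R,3R,4S)-11, 0 °C). Base-triggered E1cB loss of sulfinate releases 10 in an acid-free medium, and 5 reacts as its far more nucleophilic phenoxide inside a chiral ion pair. Acid-catalysed tautomerisation and background ionisation are switched off, and both ring bonds again form in one operation to give 11.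

Step 4. Carbon–carbon bond formation may be sluggish because the para-formyl group deactivates the phenoxide. The product may also lose water prematurely and be attacked by a second phenoxide. The fallback sets out from 6 and returns at 10, bypassing the alcohol.
- Iodination of 6 (N-iodosuccinimide, MeCN) at one of the two equivalent positions ortho to the hydroxyl gives 4-hydroxy-3-iodo-2,6-dimethoxybenzaldehyde F2.
- Suzuki–Miyaura coupling of F2 with (E)-3-methylbut-1-enylboronic acid pinacol ester (Pd(dppf)Cl2, K2CO3, dioxane/H2O, 80 °C) gives 4-hydroxy-2,6-dimethoxy-3-[(E)-3-methylbut-1-enyl]benzaldehyde F3.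
- F3 is fed slowly, in place of 9, into the step 5 mixture. The phosphoric acid protonates its terminal alkene carbon (the known activation of ortho-hydroxystyrenes as methide precursors) and so enters the route at 10.

Step 6. The Lewis acid may ionise the O1–C2 bond. Re-closure through the newly freed C5 hydroxyl would then lose regiochemical integrity. Cleavage of the second methoxy group may also stall. The fallback sets out from 11 and returns at 12. It switches ring B off electronically before the ethers are cut.
- Acetylation (Ac2O, pyridine, 0 °C) gives the ring B tri-O-acetate of 11, (2R,3R,4S)-2-(2,4,6-triacetoxy-3,5-diformylphenyl)-4-isobutyl-3-isopropyl-5,7-dimethoxychroman-6-carbaldehyde F4. Its acylated aryl group can no longer support a cation at C2.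
- Chelation-controlled cleavage with BCl3 (CH2Cl2, −78 °C to rt) gives (2R,3R,4S)-2-(2,4,6-triacetoxy-3,5-diformylphenyl)-5,7-dihydroxy-4-isobutyl-3-isopropylchroman-6-carbaldehyde F5.
- Neutral deacetylation of the activated aryl acetates (NH4OAc, aq MeOH, rt) gives 12.

Further compounds
F1 | step 5 | 4-hydroxy-2,6-dimethoxy-3-[3-methyl-1-(4-methylphenyl)sulfonylbutyl]benzaldehyde | CC(C)CC(c1c(O)cc(OC)c(C=O)c1OC)S(=O)(=O)c1ccc(C)cc1
F2 | step 4 | 4-hydroxy-3-iodo-2,6-dimethoxybenzaldehyde | COc1cc(O)c(I)c(OC)c1C=O
F3 | step 4 | 4-hydroxy-2,6-dimethoxy-3-[(E)-3-methylbut-1-enyl]benzaldehyde | CC(C)/C=C/c1c(O)cc(OC)c(C=O)c1OC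
F4 | step 6 | (2R,3R,4S)-2-(2,4,6-triacetoxy-3,5-diformylphenyl)-4-isobutyl-3-isopropyl-5,7-dimethoxychroman-6-carbaldehyde | CC(C)C[C@@H]1c2c(cc(OC)c(C=O)c2OC)O[C@@H](c2c(OC(C)=O)c(C=O)c(OC(C)=O)c(C=O)c2OC(C)=O)[C@@H]1C(C)C
F5 | step 6 | (2R,3R,4S)-2-(2,4,6-triacetoxy-3,5-diformylphenyl)-5,7-dihydroxy-4-isobutyl-3-isopropylchroman-6-carbaldehyde | CC(C)C[C@@H]1c2c(cc(O)c(C=O)c2O)O[C@@H](c2c(OC(C)=O)c(C=O)c(OC(C)=O)c(C=O)c2OC(C)=O)[C@@H]1C(C)C
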